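**Plan**
- Retrosynthesis: the central ArCH2–CH2Ar bond is cut first, giving two identical halves with the catechols as methyl ethers and the benzylic carbon as CH3. In each half the C1 methyl is traced back to a vinyl group and the C3 methylene to a ketone.
- Enabling feature (ring numbering: C1 = quaternary carbon with aryl and methyl, C2 = CMe2, C3–C5 = CH2): C1 carries a methyl and ring carbon C5. Written as two vinyl groups, they make C1 prochiral, so ring bond C3–C4 is cut as a hydroacylation of an achiral divinyl aldehyde.
- The C1–C2 bond between the two quaternary carbons is cut by an Ireland–Claisen rearrangement of a 3-arylpenta-2,4-dienyl isobutyrate. The aryl–C1 bond goes back to a creosol-derived aryl iodide, ethyl propiolate and a vinyl cuprate.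
- Forward: aryl iodide → ynoate → dienol → isobutyrate → Claisen acid → aldehyde → cyclopentanone (the only ring formed) → vinyl to methyl and C=O to CH2 → benzylic homocoupling joins the halves → demethylation.
- Stereochemistry: both (S) centres come from one event, the choice of the chiral rhodium catalyst between the two enantiotopic vinyl groups. No later step makes or breaks a bond at C1.

Key step: step 10

Assumption: BINAP is used as the ligand antipode that leads to (S)-17; the sense of induction is checked in a pilot run.

Step 1
Reactants: 1 creosol (2-methoxy-4-methylphenol)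
Product: 2 2-iodo-6-methoxy-4-methylphenol
Conditions: I2, NaHCO3, THF/H2O, 0 °C to rt
Reagents that add atoms: iodine, II
Why: Electrophilic aromatic iodination of the phenol, in which the para position is blocked by the methyl group, so iodine should enter the one free position ortho to the hydroxyl.

Step 2
Reactants: 2 2-iodo-6-methoxy-4-methylphenol
Product: 3 1-iodo-2,3-dimethoxy-5-methylbenzene
Conditions: MeI, K2CO3, acetone, reflux
Reagents that add atoms: iodomethane, CI
Why: Williamson O-methylation of the phenoxide (SN2 at MeI) installs the second methyl ether, which serves as catechol protection to the last step.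

Step 3
Reactants: 3 1-iodo-2,3-dimethoxy-5-methylbenzene; 4 ethyl propiolate
Product: 5 ethyl 3-(2,3-dimethoxy-5-methylphenyl)prop-2-ynoate
Conditions: PdCl2(PPh3)2 (3 mol %), CuI (6 mol %), K2CO3, THF, 65 °C, slow addition of 4
Reagents that add atoms: none
Why: Sonogashira coupling of the aryl iodide with the terminal alkyne, run with a carbonate base instead of an amine so that aza-Michael addition to and oligomerisation of the propiolate are avoided.

Step 4
Reactants: 5 ethyl 3-(2,3-dimethoxy-5-methylphenyl)prop-2-ynoate; 6 vinylmagnesium bromide
Product: 7 ethyl (2Z)-3-(2,3-dimethoxy-5-methylphenyl)penta-2,4-dienoate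
Conditions: CH2=CHMgBr (2.2 equiv), CuI (1.1 equiv), THF, −78 °C; then 5; aq. NH4Cl at −78 °C
Reagents that add atoms: none
Why: Syn-carbocupration (conjugate addition) of the divinylcuprate should place the vinyl group on the aryl-bearing β-carbon and give mainly the (2Z)-dienoate after cold protonation; the alkene geometry is of no consequence because both isomers converge on the same achiral acid in step 7.

Step 5
Reactants: 7 ethyl (2Z)-3-(2,3-dimethoxy-5-methylphenyl)penta-2,4-dienoate
Product: 8 (2Z)-3-(2,3-dimethoxy-5-methylphenyl)penta-2,4-dien-1-ol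
Conditions: i-Bu2AlH (2.5 equiv), CH2Cl2, −78 °C; aq. KNa tartrate
Reagents that add atoms: none
Why: 1,2-Reduction of the conjugated ester by the aluminium hydride at low temperature should give the allylic alcohol without touching the diene.

Step 6
Reactants: 8 (2Z)-3-(2,3-dimethoxy-5-methylphenyl)penta-2,4-dien-1-ol; 9 isobutyryl chloride
Product: 10 (2Z)-3-(2,3-dimethoxy-5-methylphenyl)penta-2,4-dien-1-yl 2-methylpropanoate
Conditions: Et3N, DMAP (cat.), CH2Cl2, 0 °C
Reagents that add atoms: none
Why: DMAP-catalysed acylation (nucleophilic acyl substitution) under basic conditions, which the ionisation-prone dienyl alcohol tolerates.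

Step 7
Reactants: 10 (2Z)-3-(2,3-dimethoxy-5-methylphenyl)penta-2,4-dien-1-yl 2-methylpropanoate
Product: 14 3-(2,3-dimethoxy-5-methylphenyl)-3-ethenyl-2,2-dimethylpent-4-enoic acid, via lithium enolate 11 (not isolated), via silyl ketene acetal 12 (not isolated), via trimethylsilyl ester 13 (not isolated)
Conditions: LiN(i-Pr)2, THF, −78 °C; Me3SiCl, −78 °C to rt, then 60 °C; dilute aq. HCl
Reagents that add atoms: none
Why: Ireland–Claisen rearrangement, in which the tetrasubstituted silyl ketene acetal undergoes the [3,3]-sigmatropic shift onto the aryl- and vinyl-bearing allyl terminus, forming the C1–C2 bond between two quaternary carbons and, by allylic transposition, the second vinyl group, so that the product is achiral.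

Step 8
Reactants: 14 3-(2,3-dimethoxy-5-methylphenyl)-3-ethenyl-2,2-dimethylpent-4-enoic acid
Product: 15 3-(2,3-dimethoxy-5-methylphenyl)-3-ethenyl-2,2-dimethylpent-4-en-1-ol
Conditions: LiAlH4, THF, 0 °C to reflux; H2O, aq. NaOH
Reagents that add atoms: none
Why: Hydride reduction of the hindered carboxylic acid to the neopentyl alcohol, with alkenes and aryl ethers inert to LiAlH4.

Step 9
Reactants: 15 3-(2,3-dimethoxy-5-methylphenyl)-3-ethenyl-2,2-dimethylpent-4-en-1-ol
Product: 16 3-(2,3-dimethoxy-5-methylphenyl)-3-ethenyl-2,2-dimethylpent-4-enal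
Conditions: Dess–Martin periodinane, CH2Cl2, 0 °C to rt
Reagents that add atoms: none
Why: Dess–Martin oxidation should stop at the aldehyde, which has no α-hydrogen and therefore cannot enolise.

Step 10
Reactants: 16 3-(2,3-dimethoxy-5-methylphenyl)-3-ethenyl-2,2-dimethylpent-4-enal
Product: 17 (3S)-3-(2,3-dimethoxy-5-methylphenyl)-3-ethenyl-2,2-dimethylcyclopentan-1-one
Conditions: [Rh(BINAP)]BF4 (5 mol %, enantiomer giving (S)-17, from [Rh(nbd)(BINAP)]BF4 and H2), degassed CH2Cl2, rt to 40 °C
Reagents that add atoms: none
Why: Oxidative addition of the aldehyde C–H bond to the cationic monovalent rhodium centre gives an acyl rhodium hydride, one vinyl group inserts into Rh–H with the metal going to the terminal carbon, and reductive elimination from the six-membered acyl rhodacycle forms ring bond C3–C4. The closest known reaction type is the rhodium-bisphosphine-catalysed enantioselective cyclisation of 4-pentenals to cyclopentanones, including substrates in which two enantiotopic alkenes on C3 of the pentenal are told apart. The one ring is closed in a formal 5-endo-trig hydroacylation (acyl carbon to the distal alkene carbon), the 4-exo alternative leading to a strained cyclobutanone being ruled out by the chain length. The single new stereocentre, C1 of the target ring, is set by the chiral bisphosphine, which decides which of the two enantiotopic vinyl groups is hydrometalated; the new ring CH2 carbons are not stereogenic, so group selection is the only selectivity required. The substrate supports the closure through the Thorpe–Ingold effect of the C2 gem-dimethyl group and the quaternary C1, through the absence of α-hydrogens, and through the absence of allylic hydrogens on the vinyl groups, which excludes alkene isomerisation; decarbonylation of the acyl rhodium hydride is the competing process to watch.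

Step 11
Reactants: 17 (3S)-3-(2,3-dimethoxy-5-methylphenyl)-3-ethenyl-2,2-dimethylcyclopentan-1-one
Product: 19 (1S)-1-(2,3-dimethoxy-5-methylphenyl)-2,2-dimethyl-3-oxocyclopentane-1-carbaldehyde, via secondary ozonide 18 (not isolated)
Conditions: O3, CH2Cl2, −78 °C (Sudan red 7B end point); PPh3, −78 °C to rt
Reagents that add atoms: ozone, [O-][O+]=O
Why: Ozonolysis, in which the terminal vinyl group should react far faster than the dimethoxyarene, the dye marks the end point, and phosphine reduction of the ozonide gives the aldehyde on quaternary C1 with the stereocentre untouched.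

Step 12
Reactants: 19 (1S)-1-(2,3-dimethoxy-5-methylphenyl)-2,2-dimethyl-3-oxocyclopentane-1-carbaldehyde
Product: 21 1,2-dimethoxy-5-methyl-3-[(1S)-1,2,2-trimethylcyclopentyl]benzene, via bis-hydrazone 20 (not isolated)
Conditions: N2H4·H2O, diethylene glycol, 130 °C; then KOH, 200 °C with removal of water
Reagents that add atoms: none
Why: Wolff–Kishner reduction in the Huang–Minlon manner, in which preforming the bis-hydrazone before base is added protects the non-enolisable aldehyde from Cannizzaro or deformylation pathways, and loss of N2 should turn the formyl group into the C1 methyl and the ring ketone into C3H2 in one operation.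

Step 13
Reactants: 21 1,2-dimethoxy-5-methyl-3-[(1S)-1,2,2-trimethylcyclopentyl]benzene (two molecules)
Product: 24 1,2-bis{3,4-dimethoxy-5-[(1S)-1,2,2-trimethylcyclopentyl]phenyl}ethane, via benzylpotassium compound 22 (not isolated), via benzyl bromide 23 (not isolated)
Conditions: n-BuLi, KOt-Bu, 2,2,6,6-tetramethylpiperidine, THF, −78 °C; then BrCH2CH2Br (0.55 equiv), −78 °C to rt
Reagents that add atoms: none
Why: Benzylic metalation and oxidative homocoupling, in which the mixed lithium/potassium amide base should equilibrate to the benzylic potassium compound rather than the ring position ortho to methoxy, 1,2-dibromoethane brominates half of it with loss of ethylene, and SN2 coupling of anion and bromide joins the two halves, so that an enantioenriched monomer gives mainly the C2-symmetric (S,S)-dimer with the meso isomer as the minor by-product.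

Step 14
Reactants: 24 1,2-bis{3,4-dimethoxy-5-[(1S)-1,2,2-trimethylcyclopentyl]phenyl}ethane
Product: 25 5,5'-(ethane-1,2-diyl)bis{3-[(1S)-1,2,2-trimethylcyclopentyl]benzene-1,2-diol} (CNP0144189.1)
Conditions: BBr3 (excess), CH2Cl2, −78 °C to rt; then H2O, work-up under argon
Reagents that add atoms: none
Why: Lewis acid-mediated cleavage of the four aryl methyl ethers by BBr3 (bromide attack at methyl) should liberate both catechols without involving the quaternary stereocentres.

**Compound list**
1 | creosol (2-methoxy-4-methylphenol) | COc1cc(C)ccc1O | starting material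
2 | 2-iodo-6-methoxy-4-methylphenol | COc1cc(C)cc(I)c1O | intermediate
3 | 1-iodo-2,3-dimethoxy-5-methylbenzene | COc1cc(C)cc(I)c1OC | intermediate
4 | ethyl propiolate | CCOC(=O)C#C | starting material
5 | ethyl 3-(2,3-dimethoxy-5-methylphenyl)prop-2-ynoate | CCOC(=O)C#Cc1cc(C)cc(OC)c1OC | intermediate
6 | vinylmagnesium bromide | C=C[Mg]Br | starting material
7 | ethyl (2Z)-3-(2,3-dimethoxy-5-methylphenyl)penta-2,4-dienoate | CCOC(=O)/C=C(/C=C)c1cc(C)cc(OC)c1OC | intermediate
8 | (2Z)-3-(2,3-dimethoxy-5-methylphenyl)penta-2,4-dien-1-ol | OC/C=C(/C=C)c1cc(C)cc(OC)c1OC | intermediate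
9 | isobutyryl chloride | CC(C)C(=O)Cl | starting material
10 | (2Z)-3-(2,3-dimethoxy-5-methylphenyl)penta-2,4-dien-1-yl 2-methylpropanoate | CC(C)C(=O)OC/C=C(/C=C)c1cc(C)cc(OC)c1OC | intermediate
11 | lithium enolate of 10 (formed in the flask) | [Li+].CC(C)=C([O-])OC/C=C(/C=C)c1cc(C)cc(OC)c1OC | intermediate
12 | trimethylsilyl ketene acetal of 10 (formed in the flask) | CC(C)=C(O[Si](C)(C)C)OC/C=C(/C=C)c1cc(C)cc(OC)c1OC | intermediate
13 | trimethylsilyl 3-(2,3-dimethoxy-5-methylphenyl)-3-ethenyl-2,2-dimethylpent-4-enoate (formed in the flask) | C[Si](C)(C)OC(=O)C(C)(C)C(C=C)(C=C)c1cc(C)cc(OC)c1OC | intermediate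
14 | 3-(2,3-dimethoxy-5-methylphenyl)-3-ethenyl-2,2-dimethylpent-4-enoic acid | OC(=O)C(C)(C)C(C=C)(C=C)c1cc(C)cc(OC)c1OC | intermediate
15 | 3-(2,3-dimethoxy-5-methylphenyl)-3-ethenyl-2,2-dimethylpent-4-en-1-ol | OCC(C)(C)C(C=C)(C=C)c1cc(C)cc(OC)c1OC | intermediate
16 | 3-(2,3-dimethoxy-5-methylphenyl)-3-ethenyl-2,2-dimethylpent-4-enal | O=CC(C)(C)C(C=C)(C=C)c1cc(C)cc(OC)c1OC | intermediate
17 | (3S)-3-(2,3-dimethoxy-5-methylphenyl)-3-ethenyl-2,2-dimethylcyclopentan-1-one | C=C[C@@]1(CCC(=O)C1(C)C)c1cc(C)cc(OC)c1OC | intermediate
18 | secondary ozonide (1,2,4-trioxolane) of 17, mixture at the trioxolane carbon (formed in the flask) | C1(OCOO1)[C@@]2(CCC(=O)C2(C)C)c3cc(C)cc(OC)c3OC | intermediate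
19 | (1S)-1-(2,3-dimethoxy-5-methylphenyl)-2,2-dimethyl-3-oxocyclopentane-1-carbaldehyde | O=C[C@@]1(CCC(=O)C1(C)C)c1cc(C)cc(OC)c1OC | intermediate
20 | bis-hydrazone of 19 (formed in the flask) | NN=C[C@@]1(CCC(=NN)C1(C)C)c1cc(C)cc(OC)c1OC | intermediate
21 | 1,2-dimethoxy-5-methyl-3-[(1S)-1,2,2-trimethylcyclopentyl]benzene | C[C@@]1(CCCC1(C)C)c1cc(C)cc(OC)c1OC | intermediate
22 | {3,4-dimethoxy-5-[(1S)-1,2,2-trimethylcyclopentyl]benzyl}potassium (formed in the flask) | C[C@@]1(CCCC1(C)C)c1cc([CH2-])cc(OC)c1OC.[K+] | intermediate
23 | 5-(bromomethyl)-1,2-dimethoxy-3-[(1S)-1,2,2-trimethylcyclopentyl]benzene (formed in the flask) | C[C@@]1(CCCC1(C)C)c1cc(CBr)cc(OC)c1OC | intermediate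
24 | 1,2-bis{3,4-dimethoxy-5-[(1S)-1,2,2-trimethylcyclopentyl]phenyl}ethane | C[C@@]1(CCCC1(C)C)c1cc(CCc2cc(OC)c(OC)c(c2)[C@@]3(C)CCCC3(C)C)cc(OC)c1OC | intermediate
25 | 5,5'-(ethane-1,2-diyl)bis{3-[(1S)-1,2,2-trimethylcyclopentyl]benzene-1,2-diol} | CC1(C)CCC[C@]1(C)c1cc(CCc2cc(O)c(O)c([C@@]3(C)CCCC3(C)C)c2)cc(O)c1O | target

**Totals and risks**

Total step count: 14. Longest linear sequence: 14 steps (1 to 25).

Steps most likely to fail:

Step 10. The acyl rhodium hydride of the congested aldehyde may decarbonylate and tie up the catalyst as a carbonyl complex, or the ligand may discriminate poorly between the two enantiotopic vinyl groups, so that the ketone forms with low enantiomeric purity. The fallback sets out from 16 and closes the ring with the more active achiral catalyst [Rh(dppe)]BF4 (cationic monovalent rhodium) to racemic 3-(2,3-dimethoxy-5-methylphenyl)-3-ethenyl-2,2-dimethylcyclopentan-1-one F1. Reduction with BH3·SMe2 and the (S)-methyl-CBS oxazaborolidine should deliver hydride to the same carbonyl face of both enantiomers (reagent control, CMe2 as the large group). The racemate thereby becomes two diastereomeric alcohols, (1R,3R)-3-(2,3-dimethoxy-5-methylphenyl)-3-ethenyl-2,2-dimethylcyclopentan-1-ol F2 (from the (S)-ketone) and its (1R,3S)-isomer F3. They should be separable by chromatography, and Dess–Martin oxidation of F2 comes back to the route at 17.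

Step 13. Metalation may occur at the ring position ortho to the methoxy group instead of the benzylic methyl, or the bromine transfer may outrun the coupling, so that anion and bromide are not present together. The fallback sets out from 21 and separates the two events. Radical benzylic bromination (N-bromosuccinimide, AIBN, PhCF3, reflux, visible light) gives benzyl bromide 23, now isolated; the ring position para to the conjugating methoxy group is shielded by the tertiary cyclopentyl group. Reductive homocoupling with Ni(cod)2 (zerovalent nickel) in DMF at rt then comes back to the route at 24. This detour makes no compound outside the list (F0).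

Step 3. Oligomerisation of the electron-poor alkyne and its oxidative homocoupling may outpace the slow oxidative addition of the hindered, electron-rich aryl iodide. The fallback sets out from 3 and builds the ynoate in stages. Sonogashira coupling with trimethylsilylacetylene (PdCl2(PPh3)2, CuI, Et3N) gives [(2,3-dimethoxy-5-methylphenyl)ethynyl]trimethylsilane F4. K2CO3 in MeOH removes the silyl group to give 1-ethynyl-2,3-dimethoxy-5-methylbenzene F5. Deprotonation with n-BuLi in THF at −78 °C and acylation of the lithium acetylide with ethyl chloroformate comes back to the route at 5.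

**Further compounds**
F1 | step 10 | racemic 3-(2,3-dimethoxy-5-methylphenyl)-3-ethenyl-2,2-dimethylcyclopentan-1-one | C=CC1(CCC(=O)C1(C)C)c1cc(C)cc(OC)c1OC
F2 | step 10 | (1R,3R)-3-(2,3-dimethoxy-5-methylphenyl)-3-ethenyl-2,2-dimethylcyclopentan-1-ol | C=C[C@@]1(CC[C@@H](O)C1(C)C)c1cc(C)cc(OC)c1OC
F3 | step 10 | (1R,3S)-3-(2,3-dimethoxy-5-methylphenyl)-3-ethenyl-2,2-dimethylcyclopentan-1-ol | C=C[C@]1(CC[C@@H](O)C1(C)C)c1cc(C)cc(OC)c1OC
F0 | step 13 | none | none
F4 | step 3 | [(2,3-dimethoxy-5-methylphenyl)ethynyl]trimethylsilane | C[Si](C)(C)C#Cc1cc(C)cc(OC)c1OC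
F5 | step 3 | 1-ethynyl-2,3-dimethoxy-5-methylbenzene | C#Cc1cc(C)cc(OC)c1OC
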